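With OH on C1, Br on C2, C3 and C6, CH2OH on C4 and H on C5, the plan removes C2 from the benzene ring. In the five-membered ring that is left, the C3 bromine (meta to the hydroxyl in the arene) is simply a substituent alpha to the C1 carbonyl; this is the feature exploited. Dibromocarbene adds across the C1=C3 silyl enol ether bond, making C1–C2 and C2–C3; the gem-dibromocyclopropane then ionises, cutting the old C1–C3 bond and shedding the C4 proton, so the arene appears with all substituents placed. The precursor is racemic 1,3-dibromo-2-silyloxy-5-(silyloxymethyl)cyclopenta-1,3-diene, made cold and kept away from alkoxide.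

Key step: step 6

Assumption: the target is achiral, so all chiral intermediates are carried as racemates or diastereomer mixtures; every such stereocentre is destroyed by step 6.

Step 1
Reactants: 1 cyclopent-3-en-1-ylmethanol; 2 tert-butyldimethylsilyl chloride
Product: 3 tert-butyl(cyclopent-3-en-1-ylmethoxy)dimethylsilane
Conditions: TBSCl, imidazole, DMF, 0 °C to rt
Reagents that add atoms: tert-butyldimethylsilyl chloride 2, CC(C)(C)[Si](C)(C)Cl
Why: Imidazole-mediated O-silylation of an unhindered primary alcohol, the silyl ether being chosen because it is a poor leaving group next to the later acidic ring C–H and leaves together with the aryl silyl ether at the end.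

Step 2
Reactants: 3 tert-butyl(cyclopent-3-en-1-ylmethoxy)dimethylsilane; 4 oxygen
Product: 7 racemic 4-[(tert-butyldimethylsilyloxy)methyl]cyclopent-2-en-1-one, via allylic hydroperoxide 5 (not isolated), via allylic peracetate 6 (not isolated)
Conditions: O2, 5,10,15,20-tetraphenylporphyrin (cat.), hν (visible), Ac2O, pyridine, 4-(dimethylamino)pyridine (cat.), CH2Cl2, rt
Reagents that add atoms: oxygen 4, O=O
Why: The Schenck ene reaction of singlet oxygen with the symmetrical cyclopentene shifts the double bond and places OOH on a former alkene carbon, and acetylation followed by base-induced (Kornblum–DeLaMare-type) loss of acetate should give the enone with the side chain necessarily gamma to the carbonyl, the single new stereocentre being racemic.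

Step 3
Reactants: 7 racemic 4-[(tert-butyldimethylsilyloxy)methyl]cyclopent-2-en-1-one; 8 bromine
Product: 10 racemic 2-bromo-4-[(tert-butyldimethylsilyloxy)methyl]cyclopent-2-en-1-one, via trans-2,3-dibromo ketone 9 (not isolated)
Conditions: Br2, CH2Cl2, 0 °C; then Et3N, 0 °C
Reagents that add atoms: bromine 8, BrBr
Why: Anti addition of bromine to the enone followed by E1cB loss of HBr (acidic alpha proton, beta bromide) is the standard bromination–dehydrobromination route to 2-bromocycloalk-2-enones and leaves the silyl ether and the C4 centre untouched.

Step 4
Reactants: 10 racemic 2-bromo-4-[(tert-butyldimethylsilyloxy)methyl]cyclopent-2-en-1-one; 11 N-bromosuccinimide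
Product: 14 racemic 2,5-dibromo-4-[(tert-butyldimethylsilyloxy)methyl]cyclopent-2-en-1-one as a cis/trans mixture, via lithium dienolate 12 (not isolated), via trimethylsilyl dienol ether 13 (not isolated)
Conditions: LiN(SiMe3)2, TMSCl, THF, −78 °C; then NBS, −78 to 0 °C
Reagents that add atoms: N-bromosuccinimide 11, O=C1CCC(=O)N1Br
Why: Kinetic deprotonation of an enone by a lithium amide takes the alpha-prime proton, immediate O-silylation stops enolate equilibration and self-condensation, and electrophilic bromination of the silyl enol ether by N-bromosuccinimide then places bromine on that carbon, the new centre (expected mostly trans to the side chain) being irrelevant because it is flattened in step 5.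

Step 5
Reactants: 14 racemic 2,5-dibromo-4-[(tert-butyldimethylsilyloxy)methyl]cyclopent-2-en-1-one; 15 tert-butyldimethylsilyl trifluoromethanesulfonate
Product: 16 racemic 1,3-dibromo-2-(tert-butyldimethylsilyloxy)-5-[(tert-butyldimethylsilyloxy)methyl]cyclopenta-1,3-diene
Conditions: TBSOTf, Et3N, CH2Cl2, −78 °C; cold pentane/pH 7 buffer work-up, crude used at once below −20 °C
Reagents that add atoms: tert-butyldimethylsilyl trifluoromethanesulfonate 15, CC(C)(C)[Si](C)(C)OS(=O)(=O)C(F)(F)F
Why: In this soft enolisation O-silylation makes the CHBr proton, flanked by the oxocarbenium carbon and bromine, the most acidic and most accessible one, so the cross-conjugated 2-silyloxydiene with its enol ether double bond toward the brominated carbon should form in preference to the extended isomer, while the low temperature suppresses HBr loss and 1,5-hydrogen shifts.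

Step 6
Reactants: 16 racemic 1,3-dibromo-2-(tert-butyldimethylsilyloxy)-5-[(tert-butyldimethylsilyloxy)methyl]cyclopenta-1,3-diene; 17 carbon tetrabromide
Product: 19 tert-butyl{2,3,6-tribromo-4-[(tert-butyldimethylsilyloxy)methyl]phenoxy}dimethylsilane, via tetrabromobicyclohexene 18 (not isolated)
Conditions: CBr4 (3 equiv), MeLi (2.5 equiv, slow addition), Et2O, −78 °C, then to 0 °C
Reagents that add atoms: carbon tetrabromide 17, BrC(Br)(Br)Br
Why: Proposed new method: bromine–lithium exchange between CBr4 and MeLi gives tribromomethyllithium, which delivers dibromocarbene at −78 °C without alkoxide; the electrophilic singlet carbene adds in one concerted step to the C1=C3 enol ether bond of 16 (target numbering) to give the 6,6-dibromobicyclo[3.1.0]hexene 18, whose endo C2–Br bond ionises on warming in concert with disrotatory cleavage of the C1–C3 bond to a silyloxy-stabilised cyclohexadienyl cation, the C4-protonated arenium ion of 19, which gives up its C4 proton to excess carbenoid. The closest known reactions are the dihalocarbene ring expansion of cyclic silyl enol ethers to 2-halocycloalk-2-enones and the dihalocarbene conversion of cyclopentadienes and indenes into halobenzenes and 2-halonaphthalenes. The six-membered ring is closed by ring expansion and not by a cyclisation: C1–C2 and C2–C3 are made in the cheletropic [2+1] addition and the ring grows when the two-electron cyclopropyl-to-allyl electrocyclic opening cuts the shared bond. No stereocentre is created, and the C4 centre and the face of carbene attack are both erased on aromatisation. The step needs site selectivity between the two bromoalkenes and must leave the doubly allylic C4–H in place until the end; the first is secured because only C1=C3 carries the silyloxy donor while C5=C6 is an electron-poor, cross-conjugated vinyl bromide, and the second because MeLi is consumed by exchange with excess CBr4 and the temperature is too low for 1,5-hydrogen shifts that would move the enol ether bond to C1=C6.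

Step 7
Reactants: 19 tert-butyl{2,3,6-tribromo-4-[(tert-butyldimethylsilyloxy)methyl]phenoxy}dimethylsilane
Product: 21 2,3,6-tribromo-4-(hydroxymethyl)phenol, via mono-silylated phenol 20 (not isolated)
Conditions: Bu4NF, AcOH, THF, 0 °C to rt
Reagents that add atoms: none
Why: Fluoride-induced desilylation removes the aryl silyl ether first and then the primary one, and the acetic acid buffer keeps the tribromophenol protonated so that the para-hydroxybenzyl C–O bond is not expelled through a quinone methide, which is also why acidic methanol is avoided.

Compound list (chiral compounds are racemic or diastereomer mixtures, so their SMILES carry no stereodescriptors)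

1 | cyclopent-3-en-1-ylmethanol | OCC1CC=CC1 | starting material
2 | tert-butyldimethylsilyl chloride | CC(C)(C)[Si](C)(C)Cl | starting material
3 | tert-butyl(cyclopent-3-en-1-ylmethoxy)dimethylsilane (achiral) | CC(C)(C)[Si](C)(C)OCC1CC=CC1 | intermediate
4 | oxygen | O=O | starting material
5 | 4-[(tert-butyldimethylsilyloxy)methyl]cyclopent-2-en-1-yl hydroperoxide (racemic, cis/trans mixture) | CC(C)(C)[Si](C)(C)OCC1CC(OO)C=C1 | intermediate (not isolated)
6 | 4-[(tert-butyldimethylsilyloxy)methyl]cyclopent-2-en-1-yl peroxyacetate (racemic, cis/trans mixture) | CC(C)(C)[Si](C)(C)OCC1CC(OOC(C)=O)C=C1 | intermediate (not isolated)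
7 | 4-[(tert-butyldimethylsilyloxy)methyl]cyclopent-2-en-1-one (racemic) | CC(C)(C)[Si](C)(C)OCC1CC(=O)C=C1 | intermediate
8 | bromine | BrBr | starting material
9 | 2,3-dibromo-4-[(tert-butyldimethylsilyloxy)methyl]cyclopentan-1-one (2,3-trans, racemic) | CC(C)(C)[Si](C)(C)OCC1CC(=O)C(Br)C1Br | intermediate (not isolated)
10 | 2-bromo-4-[(tert-butyldimethylsilyloxy)methyl]cyclopent-2-en-1-one (racemic) | CC(C)(C)[Si](C)(C)OCC1CC(=O)C(Br)=C1 | intermediate
11 | N-bromosuccinimide | O=C1CCC(=O)N1Br | starting material
12 | lithium 5-bromo-3-[(tert-butyldimethylsilyloxy)methyl]cyclopenta-1,4-dien-1-olate (racemic) | [Li]OC1=CC(CO[Si](C)(C)C(C)(C)C)C=C1Br | intermediate (not isolated)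
13 | 5-bromo-3-[(tert-butyldimethylsilyloxy)methyl]-1-(trimethylsilyloxy)cyclopenta-1,4-diene (racemic) | C[Si](C)(C)OC1=CC(CO[Si](C)(C)C(C)(C)C)C=C1Br | intermediate (not isolated)
14 | 2,5-dibromo-4-[(tert-butyldimethylsilyloxy)methyl]cyclopent-2-en-1-one (racemic, cis/trans mixture) | CC(C)(C)[Si](C)(C)OCC1C=C(Br)C(=O)C1Br | intermediate
15 | tert-butyldimethylsilyl trifluoromethanesulfonate | CC(C)(C)[Si](C)(C)OS(=O)(=O)C(F)(F)F | starting material
16 | 1,3-dibromo-2-(tert-butyldimethylsilyloxy)-5-[(tert-butyldimethylsilyloxy)methyl]cyclopenta-1,3-diene (racemic) | CC(C)(C)[Si](C)(C)OCC1C=C(Br)C(O[Si](C)(C)C(C)(C)C)=C1Br | intermediate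
17 | carbon tetrabromide | BrC(Br)(Br)Br | starting material
18 | 2,5,6,6-tetrabromo-1-(tert-butyldimethylsilyloxy)-4-[(tert-butyldimethylsilyloxy)methyl]bicyclo[3.1.0]hex-2-ene (racemic, diastereomer mixture) | CC(C)(C)[Si](C)(C)OCC1C=C(Br)C2(O[Si](C)(C)C(C)(C)C)C1(Br)C2(Br)Br | intermediate (not isolated)
19 | tert-butyl{2,3,6-tribromo-4-[(tert-butyldimethylsilyloxy)methyl]phenoxy}dimethylsilane (achiral) | CC(C)(C)[Si](C)(C)OCc1cc(Br)c(O[Si](C)(C)C(C)(C)C)c(Br)c1Br | intermediate
20 | 2,3,6-tribromo-4-[(tert-butyldimethylsilyloxy)methyl]phenol (achiral) | CC(C)(C)[Si](C)(C)OCc1cc(Br)c(O)c(Br)c1Br | intermediate (not isolated)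
21 | 2,3,6-tribromo-4-(hydroxymethyl)phenol (achiral) | OCc1cc(Br)c(O)c(Br)c1Br | target

Total step count: 7
Longest linear sequence: 7 steps (1 to 21)

Steps most likely to fail

Step 6. Proton transfer from C4 of 16 to the carbenoid or to MeLi may outrun cyclopropanation, giving a cyclopentadienide in which the positions of the double bonds, and with them the site selectivity, are lost. Carbene transfer to the tetrasubstituted, bromine-bearing enol ether may also be slow. The fallback uses only known arene chemistry, sets out from bromine 8 and a purchased arene, and rejoins the route at target 21. 2-Bromo-4-hydroxybenzaldehyde F1, which already holds the bromine meta to the hydroxyl, is brominated at both positions ortho to the hydroxyl (Br2, NaOAc, AcOH, rt; phenol-directed electrophilic aromatic substitution, the para position being blocked by the formyl group) to give 2,3,5-tribromo-4-hydroxybenzaldehyde F2. Reduction of the aldehyde (NaBH4, THF/MeOH, 0 °C) then gives 21.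

Step 5. The amine may remove the ring proton gamma to the carbonyl instead, so that HBr is lost to a cyclopentadienone that dimerises, or it may shuttle protons in 16 during reaction and work-up so that the enol ether double bond migrates. The fallback makes the enolate by reduction instead of deprotonation, sets out from 14 and rejoins at 16. A second bromination at the CHBr carbon (NBS, NH4OAc cat., Et2O, rt; ammonium-acetate-catalysed alpha-bromination) gives racemic 2,5,5-tribromo-4-[(tert-butyldimethylsilyloxy)methyl]cyclopent-2-en-1-one F3. Zinc insertion into one geminal C–Br bond (Zn dust, THF, −20 °C; Reformatsky-type) gives the bromozinc enolate F4 regiospecifically and without a Brønsted base, and O-silylation (TBSOTf, −78 °C) gives 16.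

Step 4. Gamma deprotonation, conjugate self-addition of the bromoenone enolate, or proton exchange leading to over-bromination may erode the alpha-prime monobromination. The fallback reverses the order of the two brominations so that enolisation is done on the bromine-free enone; it sets out from 7 and rejoins at 14. Soft enolisation (TMSOTf, Et3N, CH2Cl2, 0 °C) gives the trimethylsilyl dienol ether F5, and NBS (THF, −78 °C) gives racemic 5-bromo-4-[(tert-butyldimethylsilyloxy)methyl]cyclopent-2-en-1-one F6. Bromine addition to the enone (Br2, CH2Cl2, −20 °C) gives the tribromo ketone F7, and E1cB loss of HBr (Et3N, 1 equiv, −20 °C) gives 14.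

Further compounds

F1 | step 6 | 2-bromo-4-hydroxybenzaldehyde (purchased) | O=Cc1ccc(O)cc1Br
F2 | step 6 | 2,3,5-tribromo-4-hydroxybenzaldehyde | O=Cc1cc(Br)c(O)c(Br)c1Br
F3 | step 5 | 2,5,5-tribromo-4-[(tert-butyldimethylsilyloxy)methyl]cyclopent-2-en-1-one (racemic) | CC(C)(C)[Si](C)(C)OCC1C=C(Br)C(=O)C1(Br)Br
F4 | step 5 | bromozinc 2,5-dibromo-3-[(tert-butyldimethylsilyloxy)methyl]cyclopenta-1,4-dien-1-olate (racemic) | CC(C)(C)[Si](C)(C)OCC1C=C(Br)C(O[Zn]Br)=C1Br
F5 | step 4 | 3-[(tert-butyldimethylsilyloxy)methyl]-1-(trimethylsilyloxy)cyclopenta-1,4-diene (racemic) | C[Si](C)(C)OC1=CC(CO[Si](C)(C)C(C)(C)C)C=C1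
F6 | step 4 | 5-bromo-4-[(tert-butyldimethylsilyloxy)methyl]cyclopent-2-en-1-one (racemic, cis/trans mixture) | CC(C)(C)[Si](C)(C)OCC1C=CC(=O)C1Br
F7 | step 4 | 2,3,5-tribromo-4-[(tert-butyldimethylsilyloxy)methyl]cyclopentan-1-one (racemic, diastereomer mixture) | CC(C)(C)[Si](C)(C)OCC1C(Br)C(Br)C(=O)C1Br
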